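**Retrosynthetic overview**
1. Target 40 ⇐ global desilylation of 39 ⇐ Suzuki coupling at the central single bond of the diene, joining the ring-B (Z)-vinyl iodide 38 to the ring-A (E)-vinylboronate 17.
2. Ring B (38) ⇐ ring-closing metathesis (forming the ring-B olefin) of the acyclic epoxy diene 37 ⇐ hydroxyl-directed epoxidation of the Z-trisubstituted allylic alcohol 36.
3. 36 ⇐ three catalyst-controlled alkynylations of enals (distal, proximal and side-chain carbinols), linked by Red-Al trans-hydroalumination/iodination steps that fix the future epoxide olefin and the Z-vinyl iodide.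
4. Ring A (17) ⇐ ring-closing metathesis of diene 13 ⇐ Brown allylation (ring-A carbinol) ⇐ Ireland–Claisen chirality transfer (ring-A methine) from (R)-but-3-yn-2-ol.
5. Ring order: ring A carbocycle (step 9); in the other branch the epoxide (step 25), then the ring B carbocycle (step 26); the two halves are joined in step 27.

Position names used below: ring-A methine = ring-A CH bearing the side chain; ring-A carbinol = ring-A CHOH; quaternary epoxide carbon and epoxide methine = the two oxirane carbons of ring B; proximal carbinol = ring-B CHOH next to the quaternary epoxide carbon; distal carbinol = ring-B CHOH next to the epoxide methine; side-chain carbinol = CHOH between ring B and the diene.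
Abbreviations: TBSO = tert-butyldimethylsilyloxy; TESO = triethylsilyloxy; pin = pinacolato; Ipc = isopinocampheyl; DMP = Dess–Martin periodinane.
Assumption: (S,S)-ProPhenol is taken as the ligand antipode that adds the zinc alkynylide to the Si face of each enal (steps 15, 19, 23); if the observed sense is opposite, (R,R)-ProPhenol is used in all three steps.

**Ring A fragment**

Step 1
Reactants: 1 (R)-but-3-yn-2-ol
Product: 3 (2E,4R)-3-methylpent-2-ene-1,4-diol, via alkenylalane 2 (not isolated)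
Conditions: Me3Al (3 equiv), Cp2ZrCl2 (0.25 equiv), CH2Cl2, 0 °C to rt; then n-BuLi, (CH2O)n, THF, −78 °C to rt; aq. HCl work-up
Reagents that add atoms: trimethylaluminium C[Al](C)C; formaldehyde (as paraformaldehyde) C=O
Why: Negishi Zr-catalysed carboalumination adds Me and Al syn across the alkyne (Me internal, Al terminal) and the derived alanate is hydroxymethylated with retention, giving the E-olefin without touching the carbinol centre.

Step 2
Reactants: 3 (2E,4R)-3-methylpent-2-ene-1,4-diol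
Product: 4 (2R,3E)-3-methyl-5-(TESO)pent-3-en-2-ol
Conditions: TESCl (1.05 equiv), imidazole, CH2Cl2, −40 °C
Reagents that add atoms: chlorotriethylsilane CC[Si](Cl)(CC)CC
Why: Selective silylation, because the unhindered primary allylic hydroxyl reacts faster than the secondary one.

Step 3
Reactants: 4 (2R,3E)-3-methyl-5-(TESO)pent-3-en-2-ol
Product: 5 (2R,3E)-3-methyl-5-(TESO)pent-3-en-2-yl 2-methylpropanoate
Conditions: i-PrCOCl, pyridine, DMAP (cat.), CH2Cl2, 0 °C to rt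
Reagents that add atoms: 2-methylpropanoyl chloride CC(C)C(Cl)=O
Why: DMAP-catalysed acylation installs the isobutyrate for the Claisen step with retention at the carbinol carbon.

Step 4
Reactants: 5 (2R,3E)-3-methyl-5-(TESO)pent-3-en-2-yl 2-methylpropanoate
Product: 8 (3S,4E)-2,2,4-trimethyl-3-[(TESO)methyl]hex-4-enoic acid, via silyl ketene acetal 6 (not isolated), via trimethylsilyl ester 7 (not isolated)
Conditions: LDA, TMSCl, THF, −78 °C to 60 °C; then aq. NH4Cl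
Reagents that add atoms: none
Why: Ireland–Claisen rearrangement through a chair transition state with the carbinol methyl equatorial transfers the C–O chirality to the new C–C bond (the future ring-A methine, S) beside the gem-dimethyl carbon and gives the E-olefin.

Step 5
Reactants: 8 (3S,4E)-2,2,4-trimethyl-3-[(TESO)methyl]hex-4-enoic acid
Product: 9 (3S,4E)-2,2,4-trimethyl-3-[(TESO)methyl]hex-4-en-1-ol
Conditions: LiAlH4, THF, 0 °C to 40 °C; Fieser work-up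
Reagents that add atoms: none
Why: Hydride reduction of the hindered acid to the neopentyl alcohol leaves the silyl ether and olefin untouched.

Step 6
Reactants: 9 (3S,4E)-2,2,4-trimethyl-3-[(TESO)methyl]hex-4-en-1-ol
Product: 10 (3S,4E)-2,2,4-trimethyl-3-[(TESO)methyl]hex-4-enal
Conditions: DMP, CH2Cl2, rt
Reagents that add atoms: none
Why: Dess–Martin oxidation gives the non-enolisable α-quaternary aldehyde without over-oxidation.

Step 7
Reactants: 10 (3S,4E)-2,2,4-trimethyl-3-[(TESO)methyl]hex-4-enal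
Product: 12 (4R,6S,7E)-5,5,7-trimethyl-6-[(TESO)methyl]nona-1,7-dien-4-ol, via borinate 11 (not isolated)
Conditions: (+)-Ipc2B(allyl) [from (−)-α-pinene], Et2O, −78 °C; then NaBO3·4H2O, THF/H2O
Reagents that add atoms: (+)-B-allyldiisopinocampheylborane C=CCB([C@H]1C[C@H]2C[C@@H]([C@@H]1C)C2(C)C)[C@H]1C[C@H]2C[C@@H]([C@@H]1C)C2(C)C
Why: Brown asymmetric allylboration is reagent-controlled; this borane adds allyl to the Re face of the aldehyde through a chair transition state and sets the ring-A carbinol as R.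

Step 8
Reactants: 12 (4R,6S,7E)-5,5,7-trimethyl-6-[(TESO)methyl]nona-1,7-dien-4-ol
Product: 13 (4R,6S,7E)-5,5,7-trimethyl-4-(TESO)-6-[(TESO)methyl]nona-1,7-diene
Conditions: TESOTf, 2,6-lutidine, CH2Cl2, −78 °C
Reagents that add atoms: triethylsilyl trifluoromethanesulfonate CC[Si](CC)(CC)OS(=O)(=O)C(F)(F)F
Why: Silyl triflate silylation protects the hindered secondary alcohol next to the quaternary carbon.

Step 9
Reactants: 13 (4R,6S,7E)-5,5,7-trimethyl-4-(TESO)-6-[(TESO)methyl]nona-1,7-diene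
Product: 14 (4R,6S)-1,5,5-trimethyl-4-(TESO)-6-[(TESO)methyl]cyclohex-1-ene
Conditions: Hoveyda–Grubbs II (5 mol%), toluene, 80 °C
Reagents that add atoms: none
Why: Ring-closing metathesis of the allyl and trisubstituted olefins closes the trisubstituted cyclohexene with loss of propene, helped by the gem-dimethyl effect; the 1,3-cis relationship follows from steps 4 and 7.

Step 10
Reactants: 14 (4R,6S)-1,5,5-trimethyl-4-(TESO)-6-[(TESO)methyl]cyclohex-1-ene
Product: 15 [(1S,5R)-2,6,6-trimethyl-5-(TESO)cyclohex-2-en-1-yl]methanol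
Conditions: PPTS (cat.), MeOH/CH2Cl2, 0 °C
Reagents that add atoms: none
Why: Acid-catalysed methanolysis removes the primary TES ether much faster than the hindered secondary one.

Step 11
Reactants: 15 [(1S,5R)-2,6,6-trimethyl-5-(TESO)cyclohex-2-en-1-yl]methanol
Product: 16 (1S,5R)-2,6,6-trimethyl-5-(TESO)cyclohex-2-ene-1-carbaldehyde
Conditions: DMP, pyridine, CH2Cl2, 0 °C
Reagents that add atoms: none
Why: Buffered Dess–Martin oxidation gives the β,γ-unsaturated aldehyde under non-basic conditions that neither epimerise the ring methine nor move the olefin into conjugation.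

Step 12
Reactants: 16 (1S,5R)-2,6,6-trimethyl-5-(TESO)cyclohex-2-ene-1-carbaldehyde
Product: 17 2-{(E)-2-[(1S,5R)-2,6,6-trimethyl-5-(TESO)cyclohex-2-en-1-yl]ethenyl}-4,4,5,5-tetramethyl-1,3,2-dioxaborolane
Conditions: CrCl2, Cl2CHBpin, LiI, THF, rt
Reagents that add atoms: 2-(dichloromethyl)-4,4,5,5-tetramethyl-1,3,2-dioxaborolane ClC(Cl)B1OC(C)(C)C(C)(C)O1
Why: Takai–Utimoto chromium(II) olefination converts the aldehyde into the E-alkenylboronate under neutral conditions.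

**Ring B fragment**

Step 13
Reactants: 18 2-methylidenepropane-1,3-diol
Product: 19 2-[(TBSO)methyl]prop-2-en-1-ol
Conditions: NaH (1.0 equiv), TBSCl (1.0 equiv), THF, 0 °C to rt
Reagents that add atoms: tert-butyl(chloro)dimethylsilane CC(C)(C)[Si](C)(C)Cl
Why: Monosilylation of the symmetrical diol via its monosodium alkoxide (McDougal protocol).

Step 14
Reactants: 19 2-[(TBSO)methyl]prop-2-en-1-ol
Product: 20 2-[(TBSO)methyl]prop-2-enal
Conditions: MnO2, CH2Cl2, rt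
Reagents that add atoms: none
Why: MnO2 oxidises the allylic alcohol selectively to the enal.

Step 15
Reactants: 20 2-[(TBSO)methyl]prop-2-enal; 21 3,3-diethoxyprop-1-yne
Product: 23 (3S)-6,6-diethoxy-2-[(TBSO)methyl]hex-1-en-4-yn-3-ol, via alkynylzinc 22 (not isolated)
Conditions: Me2Zn, (S,S)-ProPhenol (10 mol%), Ph3PO (20 mol%), toluene, 4 °C
Reagents that add atoms: none
Why: Catalytic asymmetric alkynylation (dinuclear zinc–ProPhenol) adds the zinc acetylide to the Si face of the non-enolisable enal and sets the distal ring-B carbinol.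

Step 16
Reactants: 23 (3S)-6,6-diethoxy-2-[(TBSO)methyl]hex-1-en-4-yn-3-ol
Product: 25 (2Z,4S)-1,1-diethoxy-2-iodo-5-[(TBSO)methyl]hexa-2,5-dien-4-ol, via alkenylalanate 24 (not isolated)
Conditions: Red-Al, THF, 0 °C; then I2, −78 °C to 0 °C; aq. Rochelle salt/Na2S2O3
Reagents that add atoms: iodine II
Why: Alkoxide-directed trans-hydroalumination puts hydride on the alkyne carbon next to the carbinol and aluminium on the distal one, and iodinolysis with retention gives the Z-vinyl iodide with iodine cis to the carbinol carbon.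

Step 17
Reactants: 25 (2Z,4S)-1,1-diethoxy-2-iodo-5-[(TBSO)methyl]hexa-2,5-dien-4-ol
Product: 26 (2Z,4S)-4-(TBSO)-1,1-diethoxy-2-iodo-5-[(TBSO)methyl]hexa-2,5-diene
Conditions: TBSCl, imidazole, DMAP (cat.), DMF, rt
Reagents that add atoms: tert-butyl(chloro)dimethylsilane CC(C)(C)[Si](C)(C)Cl
Why: Imidazole-mediated silylation protects the secondary allylic alcohol without activating the acetal.

Step 18
Reactants: 26 (2Z,4S)-4-(TBSO)-1,1-diethoxy-2-iodo-5-[(TBSO)methyl]hexa-2,5-diene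
Product: 28 (2E,4S)-4-(TBSO)-2-(diethoxymethyl)-5-[(TBSO)methyl]hexa-2,5-dienal, via vinyllithium 27 (not isolated)
Conditions: t-BuLi (2.1 equiv), Et2O, −78 °C; then DMF, −78 °C to 0 °C; aq. NH4Cl
Reagents that add atoms: N,N-dimethylformamide CN(C)C=O
Why: Iodine–lithium exchange gives a configurationally stable vinyllithium that is formylated with retention, so the CHO sits cis to the silyloxy-bearing carbon.

Step 19
Reactants: 28 (2E,4S)-4-(TBSO)-2-(diethoxymethyl)-5-[(TBSO)methyl]hexa-2,5-dienal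
Product: 29 (4S,5E,7S)-7-(TBSO)-5-(diethoxymethyl)-8-[(TBSO)methyl]nona-5,8-dien-2-yn-4-ol
Conditions: propyne, Me2Zn, (S,S)-ProPhenol (20 mol%), Ph3PO, toluene, 4 °C
Reagents that add atoms: propyne CC#C
Why: The same zinc–ProPhenol alkynylation adds propynyl to the Si face of the enal and sets the proximal ring-B carbinol under catalyst control.

Step 20
Reactants: 29 (4S,5E,7S)-7-(TBSO)-5-(diethoxymethyl)-8-[(TBSO)methyl]nona-5,8-dien-2-yn-4-ol
Product: 31 (2E,4S,5E,7S)-7-(TBSO)-5-(diethoxymethyl)-8-[(TBSO)methyl]nona-2,5,8-trien-4-ol, via alkenylalanate 30 (not isolated)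
Conditions: Red-Al, THF, 0 °C to rt; then aq. Rochelle salt
Reagents that add atoms: none
Why: Alkoxide-directed trans-hydroalumination and protonolysis reduce the propargylic alcohol to the E-allylic alcohol, whose olefin is used later for ring closure.

Step 21
Reactants: 31 (2E,4S,5E,7S)-7-(TBSO)-5-(diethoxymethyl)-8-[(TBSO)methyl]nona-2,5,8-trien-4-ol
Product: 32 (2E,4S,5E,7S)-4,7-bis(TBSO)-5-(diethoxymethyl)-8-[(TBSO)methyl]nona-2,5,8-triene
Conditions: TBSOTf, 2,6-lutidine, CH2Cl2, −78 °C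
Reagents that add atoms: tert-butyldimethylsilyl trifluoromethanesulfonate CC(C)(C)[Si](C)(C)OS(=O)(=O)C(F)(F)F
Why: Low-temperature silyl triflate silylation protects the hindered bis-allylic alcohol faster than it activates the acetal.

Step 22
Reactants: 32 (2E,4S,5E,7S)-4,7-bis(TBSO)-5-(diethoxymethyl)-8-[(TBSO)methyl]nona-2,5,8-triene
Product: 33 (2E,4S)-4-(TBSO)-2-[(1S,2E)-1-(TBSO)but-2-en-1-yl]-5-[(TBSO)methyl]hexa-2,5-dienal
Conditions: oxalic acid (cat.), wet SiO2, CH2Cl2, rt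
Reagents that add atoms: water O
Why: Mild acetal hydrolysis unmasks the conjugated aldehyde without cleaving the silyl ethers or isomerising the trisubstituted olefin.

Step 23
Reactants: 33 (2E,4S)-4-(TBSO)-2-[(1S,2E)-1-(TBSO)but-2-en-1-yl]-5-[(TBSO)methyl]hexa-2,5-dienal
Product: 34 (4S,5Z,7S)-7-(TBSO)-5-[(1S,2E)-1-(TBSO)but-2-en-1-yl]-8-[(TBSO)methyl]nona-5,8-dien-2-yn-4-ol
Conditions: propyne, Me2Zn, (S,S)-ProPhenol (20 mol%), Ph3PO, toluene, 4 °C
Reagents that add atoms: propyne CC#C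
Why: A third zinc–ProPhenol alkynylation, again on the Si face, sets the side-chain carbinol as S.

Step 24
Reactants: 34 (4S,5Z,7S)-7-(TBSO)-5-[(1S,2E)-1-(TBSO)but-2-en-1-yl]-8-[(TBSO)methyl]nona-5,8-dien-2-yn-4-ol
Product: 36 (2Z,4S,5Z,7S)-7-(TBSO)-5-[(1S,2E)-1-(TBSO)but-2-en-1-yl]-2-iodo-8-[(TBSO)methyl]nona-2,5,8-trien-4-ol, via alkenylalanate 35 (not isolated)
Conditions: Red-Al, THF, 0 °C; then I2, −78 °C; aq. Rochelle salt/Na2S2O3
Reagents that add atoms: iodine II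
Why: Hydroxyl-directed trans-hydroalumination and iodinolysis give the Z-vinyl iodide (iodine on the methyl-bearing carbon, cis to the carbinol carbon), which fixes the 2Z geometry of the future diene.

Step 25
Reactants: 36 (2Z,4S,5Z,7S)-7-(TBSO)-5-[(1S,2E)-1-(TBSO)but-2-en-1-yl]-2-iodo-8-[(TBSO)methyl]nona-2,5,8-trien-4-ol
Product: 37 (1S,2Z)-1-{(2S,3S)-2-[(1S,2E)-1-(TBSO)but-2-en-1-yl]-3-[(1R)-1-(TBSO)-2-[(TBSO)methyl]prop-2-en-1-yl]oxiran-2-yl}-3-iodobut-2-en-1-ol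
Conditions: VO(acac)2 (5 mol%), t-BuOOH, CH2Cl2, 0 °C
Reagents that add atoms: tert-butyl hydroperoxide CC(C)(C)OO
Why: Vanadium-catalysed hydroxyl-directed epoxidation attacks only the trisubstituted olefin of the free allylic alcohol (the iodoalkene is deactivated) and, through 1,2-allylic strain with the geminal substituent, gives the erythro epoxy alcohol, setting both oxirane carbons.

Step 26
Reactants: 37 (1S,2Z)-1-{(2S,3S)-2-[(1S,2E)-1-(TBSO)but-2-en-1-yl]-3-[(1R)-1-(TBSO)-2-[(TBSO)methyl]prop-2-en-1-yl]oxiran-2-yl}-3-iodobut-2-en-1-ol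
Product: 38 (1S,2Z)-1-[(1S,2S,5R,6S)-2,5-bis(TBSO)-4-[(TBSO)methyl]-7-oxabicyclo[4.1.0]hept-3-en-1-yl]-3-iodobut-2-en-1-ol
Conditions: Grubbs II (10 mol%), CH2Cl2, 40 °C
Reagents that add atoms: none
Why: Ring-closing metathesis of the E-propenyl and 1,1-disubstituted olefins, held cis on the epoxide, closes the cyclohexene with loss of propene; no stereocentre is touched.

**Coupling and end game**

Step 27
Reactants: 38 (1S,2Z)-1-[(1S,2S,5R,6S)-2,5-bis(TBSO)-4-[(TBSO)methyl]-7-oxabicyclo[4.1.0]hept-3-en-1-yl]-3-iodobut-2-en-1-ol; 17 2-{(E)-2-[(1S,5R)-2,6,6-trimethyl-5-(TESO)cyclohex-2-en-1-yl]ethenyl}-4,4,5,5-tetramethyl-1,3,2-dioxaborolane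
Product: 39 (1S,2Z,4E)-1-[(1S,2S,5R,6S)-2,5-bis(TBSO)-4-[(TBSO)methyl]-7-oxabicyclo[4.1.0]hept-3-en-1-yl]-3-methyl-5-[(1S,5R)-2,6,6-trimethyl-5-(TESO)cyclohex-2-en-1-yl]penta-2,4-dien-1-ol
Conditions: Pd(PPh3)4 (10 mol%), TlOEt, THF/H2O (3:1), rt
Reagents that add atoms: none
Why: Suzuki–Miyaura coupling proceeds with retention at both sp2 carbons to give the (2Z,4E)-diene, and thallium ethoxide allows room-temperature coupling that spares the epoxy alcohol and silyl ethers.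

Step 28
Reactants: 39 (1S,2Z,4E)-1-[(1S,2S,5R,6S)-2,5-bis(TBSO)-4-[(TBSO)methyl]-7-oxabicyclo[4.1.0]hept-3-en-1-yl]-3-methyl-5-[(1S,5R)-2,6,6-trimethyl-5-(TESO)cyclohex-2-en-1-yl]penta-2,4-dien-1-ol
Product: 40 (1R,2S,5R,6S)-1-{(1S,2Z,4E)-1-hydroxy-5-[(1S,5R)-5-hydroxy-2,6,6-trimethylcyclohex-2-en-1-yl]-3-methylpenta-2,4-dien-1-yl}-4-(hydroxymethyl)-7-oxabicyclo[4.1.0]hept-3-ene-2,5-diol (CNP0389279.1)
Conditions: HF·pyridine, pyridine, THF, 0 °C to rt
Reagents that add atoms: none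
Why: Buffered fluoride desilylation removes the three TBS ethers and the TES ether without opening the epoxide or ionising the allylic alcohols.

**Compound list**

1 | (R)-but-3-yn-2-ol | C[C@@H](O)C#C | starting material
2 | dimethyl[(1E,3R)-3-(dimethylalumanyloxy)-2-methylbut-1-en-1-yl]alumane | C[C@@H](O[Al](C)C)/C(C)=C/[Al](C)C | intermediate
3 | (2E,4R)-3-methylpent-2-ene-1,4-diol | C[C@@H](O)/C(C)=C/CO | intermediate
4 | (2R,3E)-3-methyl-5-(TESO)pent-3-en-2-ol | C[C@@H](O)/C(C)=C/CO[Si](CC)(CC)CC | intermediate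
5 | (2R,3E)-3-methyl-5-(TESO)pent-3-en-2-yl 2-methylpropanoate | C[C@@H](OC(=O)C(C)C)/C(C)=C/CO[Si](CC)(CC)CC | intermediate
6 | trimethylsilyl ketene acetal of 5 | C[C@@H](OC(O[Si](C)(C)C)=C(C)C)/C(C)=C/CO[Si](CC)(CC)CC | intermediate
7 | trimethylsilyl (3S,4E)-2,2,4-trimethyl-3-[(TESO)methyl]hex-4-enoate | C[Si](C)(C)OC(=O)C(C)(C)[C@@H](CO[Si](CC)(CC)CC)/C(C)=C/C | intermediate
8 | (3S,4E)-2,2,4-trimethyl-3-[(TESO)methyl]hex-4-enoic acid | OC(=O)C(C)(C)[C@@H](CO[Si](CC)(CC)CC)/C(C)=C/C | intermediate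
9 | (3S,4E)-2,2,4-trimethyl-3-[(TESO)methyl]hex-4-en-1-ol | OCC(C)(C)[C@@H](CO[Si](CC)(CC)CC)/C(C)=C/C | intermediate
10 | (3S,4E)-2,2,4-trimethyl-3-[(TESO)methyl]hex-4-enal | O=CC(C)(C)[C@@H](CO[Si](CC)(CC)CC)/C(C)=C/C | intermediate
11 | diisopinocampheylborinate of 12 | C=CC[C@@H](OB([C@H]1C[C@H]2C[C@@H]([C@@H]1C)C2(C)C)[C@H]1C[C@H]2C[C@@H]([C@@H]1C)C2(C)C)C(C)(C)[C@@H](CO[Si](CC)(CC)CC)/C(C)=C/C | intermediate
12 | (4R,6S,7E)-5,5,7-trimethyl-6-[(TESO)methyl]nona-1,7-dien-4-ol | C=CC[C@@H](O)C(C)(C)[C@@H](CO[Si](CC)(CC)CC)/C(C)=C/C | intermediate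
13 | (4R,6S,7E)-5,5,7-trimethyl-4-(TESO)-6-[(TESO)methyl]nona-1,7-diene | C=CC[C@@H](O[Si](CC)(CC)CC)C(C)(C)[C@@H](CO[Si](CC)(CC)CC)/C(C)=C/C | intermediate
14 | (4R,6S)-1,5,5-trimethyl-4-(TESO)-6-[(TESO)methyl]cyclohex-1-ene | CC1=CC[C@@H](O[Si](CC)(CC)CC)C(C)(C)[C@H]1CO[Si](CC)(CC)CC | intermediate
15 | [(1S,5R)-2,6,6-trimethyl-5-(TESO)cyclohex-2-en-1-yl]methanol | CC1=CC[C@@H](O[Si](CC)(CC)CC)C(C)(C)[C@H]1CO | intermediate
16 | (1S,5R)-2,6,6-trimethyl-5-(TESO)cyclohex-2-ene-1-carbaldehyde | CC1=CC[C@@H](O[Si](CC)(CC)CC)C(C)(C)[C@H]1C=O | intermediate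
17 | 2-{(E)-2-[(1S,5R)-2,6,6-trimethyl-5-(TESO)cyclohex-2-en-1-yl]ethenyl}-4,4,5,5-tetramethyl-1,3,2-dioxaborolane | CC1=CC[C@@H](O[Si](CC)(CC)CC)C(C)(C)[C@H]1/C=C/B2OC(C)(C)C(C)(C)O2 | intermediate
18 | 2-methylidenepropane-1,3-diol | C=C(CO)CO | starting material
19 | 2-[(TBSO)methyl]prop-2-en-1-ol | C=C(CO)CO[Si](C)(C)C(C)(C)C | intermediate
20 | 2-[(TBSO)methyl]prop-2-enal | C=C(C=O)CO[Si](C)(C)C(C)(C)C | intermediate
21 | 3,3-diethoxyprop-1-yne | CCOC(OCC)C#C | starting material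
22 | (3,3-diethoxyprop-1-yn-1-yl)(methyl)zinc | CCOC(OCC)C#C[Zn]C | intermediate
23 | (3S)-6,6-diethoxy-2-[(TBSO)methyl]hex-1-en-4-yn-3-ol | CCOC(OCC)C#C[C@H](O)C(=C)CO[Si](C)(C)C(C)(C)C | intermediate
24 | sodium cyclic alkenylalanate (2,5-dihydro-1,2-oxaluminole) from 23 | CCOC(OCC)C1=C[C@@H](C(=C)CO[Si](C)(C)C(C)(C)C)O[Al-]1(OCCOC)OCCOC.[Na+] | intermediate
25 | (2Z,4S)-1,1-diethoxy-2-iodo-5-[(TBSO)methyl]hexa-2,5-dien-4-ol | CCOC(OCC)/C(I)=C/[C@H](O)C(=C)CO[Si](C)(C)C(C)(C)C | intermediate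
26 | (2Z,4S)-4-(TBSO)-1,1-diethoxy-2-iodo-5-[(TBSO)methyl]hexa-2,5-diene | CCOC(OCC)/C(I)=C/[C@H](O[Si](C)(C)C(C)(C)C)C(=C)CO[Si](C)(C)C(C)(C)C | intermediate
27 | vinyllithium from 26 (Li in place of I) | CCOC(OCC)/C([Li])=C/[C@H](O[Si](C)(C)C(C)(C)C)C(=C)CO[Si](C)(C)C(C)(C)C | intermediate
28 | (2E,4S)-4-(TBSO)-2-(diethoxymethyl)-5-[(TBSO)methyl]hexa-2,5-dienal | CCOC(OCC)/C(C=O)=C/[C@H](O[Si](C)(C)C(C)(C)C)C(=C)CO[Si](C)(C)C(C)(C)C | intermediate
29 | (4S,5E,7S)-7-(TBSO)-5-(diethoxymethyl)-8-[(TBSO)methyl]nona-5,8-dien-2-yn-4-ol | CCOC(OCC)/C(=C/[C@H](O[Si](C)(C)C(C)(C)C)C(=C)CO[Si](C)(C)C(C)(C)C)[C@@H](O)C#CC | intermediate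
30 | sodium cyclic alkenylalanate from 29 | CCOC(OCC)/C(=C/[C@H](O[Si](C)(C)C(C)(C)C)C(=C)CO[Si](C)(C)C(C)(C)C)[C@@H]1C=C(C)[Al-](OCCOC)(OCCOC)O1.[Na+] | intermediate
31 | (2E,4S,5E,7S)-7-(TBSO)-5-(diethoxymethyl)-8-[(TBSO)methyl]nona-2,5,8-trien-4-ol | CCOC(OCC)/C(=C/[C@H](O[Si](C)(C)C(C)(C)C)C(=C)CO[Si](C)(C)C(C)(C)C)[C@@H](O)/C=C/C | intermediate
32 | (2E,4S,5E,7S)-4,7-bis(TBSO)-5-(diethoxymethyl)-8-[(TBSO)methyl]nona-2,5,8-triene | CCOC(OCC)/C(=C/[C@H](O[Si](C)(C)C(C)(C)C)C(=C)CO[Si](C)(C)C(C)(C)C)[C@@H](O[Si](C)(C)C(C)(C)C)/C=C/C | intermediate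
33 | (2E,4S)-4-(TBSO)-2-[(1S,2E)-1-(TBSO)but-2-en-1-yl]-5-[(TBSO)methyl]hexa-2,5-dienal | O=C/C(=C/[C@H](O[Si](C)(C)C(C)(C)C)C(=C)CO[Si](C)(C)C(C)(C)C)[C@@H](O[Si](C)(C)C(C)(C)C)/C=C/C | intermediate
34 | (4S,5Z,7S)-7-(TBSO)-5-[(1S,2E)-1-(TBSO)but-2-en-1-yl]-8-[(TBSO)methyl]nona-5,8-dien-2-yn-4-ol | CC#C[C@H](O)/C(=C/[C@H](O[Si](C)(C)C(C)(C)C)C(=C)CO[Si](C)(C)C(C)(C)C)[C@@H](O[Si](C)(C)C(C)(C)C)/C=C/C | intermediate
35 | sodium cyclic alkenylalanate from 34 | CC1=C[C@H](O[Al-]1(OCCOC)OCCOC)/C(=C/[C@H](O[Si](C)(C)C(C)(C)C)C(=C)CO[Si](C)(C)C(C)(C)C)[C@@H](O[Si](C)(C)C(C)(C)C)/C=C/C.[Na+] | intermediate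
36 | (2Z,4S,5Z,7S)-7-(TBSO)-5-[(1S,2E)-1-(TBSO)but-2-en-1-yl]-2-iodo-8-[(TBSO)methyl]nona-2,5,8-trien-4-ol | C/C(I)=C/[C@H](O)/C(=C/[C@H](O[Si](C)(C)C(C)(C)C)C(=C)CO[Si](C)(C)C(C)(C)C)[C@@H](O[Si](C)(C)C(C)(C)C)/C=C/C | intermediate
37 | (1S,2Z)-1-{(2S,3S)-2-[(1S,2E)-1-(TBSO)but-2-en-1-yl]-3-[(1R)-1-(TBSO)-2-[(TBSO)methyl]prop-2-en-1-yl]oxiran-2-yl}-3-iodobut-2-en-1-ol | C/C(I)=C/[C@H](O)[C@@]1(O[C@H]1[C@H](O[Si](C)(C)C(C)(C)C)C(=C)CO[Si](C)(C)C(C)(C)C)[C@@H](O[Si](C)(C)C(C)(C)C)/C=C/C | intermediate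
38 | (1S,2Z)-1-[(1S,2S,5R,6S)-2,5-bis(TBSO)-4-[(TBSO)methyl]-7-oxabicyclo[4.1.0]hept-3-en-1-yl]-3-iodobut-2-en-1-ol | C/C(I)=C/[C@H](O)[C@]12O[C@H]1[C@H](O[Si](C)(C)C(C)(C)C)C(CO[Si](C)(C)C(C)(C)C)=C[C@@H]2O[Si](C)(C)C(C)(C)C | intermediate
39 | (1S,2Z,4E)-1-[(1S,2S,5R,6S)-2,5-bis(TBSO)-4-[(TBSO)methyl]-7-oxabicyclo[4.1.0]hept-3-en-1-yl]-3-methyl-5-[(1S,5R)-2,6,6-trimethyl-5-(TESO)cyclohex-2-en-1-yl]penta-2,4-dien-1-ol | CC1=CC[C@@H](O[Si](CC)(CC)CC)C(C)(C)[C@H]1/C=C/C(C)=C\[C@H](O)[C@]12O[C@H]1[C@H](O[Si](C)(C)C(C)(C)C)C(CO[Si](C)(C)C(C)(C)C)=C[C@@H]2O[Si](C)(C)C(C)(C)C | intermediate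
40 | (1R,2S,5R,6S)-1-{(1S,2Z,4E)-1-hydroxy-5-[(1S,5R)-5-hydroxy-2,6,6-trimethylcyclohex-2-en-1-yl]-3-methylpenta-2,4-dien-1-yl}-4-(hydroxymethyl)-7-oxabicyclo[4.1.0]hept-3-ene-2,5-diol (CNP0389279.1) | CC1=CC[C@@H](O)C(C)(C)[C@H]1/C=C/C(C)=C\[C@H](O)[C@]12O[C@H]1[C@H](O)C(CO)=C[C@@H]2O | target

**Step count and risks**

Total step count: 28 (steps 1–12 ring A fragment, steps 13–26 ring B fragment, steps 27–28 coupling and deprotection).
Longest linear sequence: 16 steps (18 → 40, steps 13–28).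

Most likely to fail, with fallbacks:

Step 19 (catalytic alkynylation of the hindered α-branched enal 28; the same concern applies to steps 15 and 23). The fallback sets out from 28 and replaces catalyst control by a ketone reduction: 1-propynylmagnesium bromide (THF, −78 °C) gives the epimeric propargylic alcohols F1, Dess–Martin oxidation gives the ynone F2, and (R)-Me-CBS/catecholborane reduction (alkenyl as the large group, propynyl as the small group) delivers the single carbinol epimer, returning to the route at 29.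

Step 26 (metathesis of two hindered olefins in the presence of the epoxy alcohol). The fallback sets out from 36 and inverts the order of ring and epoxide formation: ring-closing metathesis of 36 (Grubbs II, CH2Cl2, 40 °C) gives the cyclohexa-1,4-diene F3, and VO(acac)2/t-BuOOH epoxidation of its ring olefin, directed erythro by the side-chain hydroxyl and anti to both ring silyloxy groups, returns to the route at 38.

Step 27 (Suzuki coupling of a hindered Z-iodide next to a base-sensitive epoxy alcohol). The fallback sets out from 16 and uses base-free tin chemistry: CrCl2/Bu3SnCHBr2/LiI olefination of 16 gives the (E)-vinylstannane F4, and Stille coupling of F4 with 38 (Pd2(dba)3, AsPh3, CuI, NMP, rt) returns to the route at 39.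

**Further compounds**

F1 | step 19 | (5E,7S)-7-(TBSO)-5-(diethoxymethyl)-8-[(TBSO)methyl]nona-5,8-dien-2-yn-4-ol (epimers at the new carbinol) | CCOC(OCC)/C(=C/[C@H](O[Si](C)(C)C(C)(C)C)C(=C)CO[Si](C)(C)C(C)(C)C)C(O)C#CC
F2 | step 19 | (5Z,7S)-7-(TBSO)-5-(diethoxymethyl)-8-[(TBSO)methyl]nona-5,8-dien-2-yn-4-one | CCOC(OCC)/C(=C/[C@H](O[Si](C)(C)C(C)(C)C)C(=C)CO[Si](C)(C)C(C)(C)C)C(=O)C#CC
F3 | step 26 | (1S,2Z)-1-[(3S,6S)-3,6-bis(TBSO)-4-[(TBSO)methyl]cyclohexa-1,4-dien-1-yl]-3-iodobut-2-en-1-ol | C/C(I)=C/[C@H](O)C1=C[C@H](O[Si](C)(C)C(C)(C)C)C(CO[Si](C)(C)C(C)(C)C)=C[C@@H]1O[Si](C)(C)C(C)(C)C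
F4 | step 27 | tributyl{(E)-2-[(1S,5R)-2,6,6-trimethyl-5-(TESO)cyclohex-2-en-1-yl]ethenyl}stannane | CC1=CC[C@@H](O[Si](CC)(CC)CC)C(C)(C)[C@H]1/C=C/[Sn](CCCC)(CCCC)CCCC
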